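**Retrosynthetic overview**

- The central benzene ring is numbered C1 (styryl), C2 (prenyl), C3 (OMe), C4 (prenyl), C5 (OH), C6 (H). The route rests on its meta C3/C5 dioxygenation, which is a cyclohexane-1,3-dione in disguise: C1 is a Michael acceptor carbon, and C2 and C4 are the two enolate carbons.
- Target 19 ⇐ allyl ether 18 ⇐ phenol 17 ⇐ vinylogous ester 12. The ring is aromatized by α'-selenenylation and selenoxide elimination. The allyl group sits on the less hindered C5 oxygen of dione 11.
- 11 ⇐ keto ester 9 (hydrolysis, decarboxylation). 9 ⇐ dienone 4 + prenylmalonate 7, forming C1–C2 by Michael addition and C3–C4 by Claisen condensation.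
- 4 ⇐ cinnamaldehyde 1 + 6-methylhept-5-en-2-one 2 (Claisen–Schmidt). 7 ⇐ diethyl malonate 5 + prenyl bromide 6.
- Only one ring is formed: the central six-membered ring in step 3, made aromatic in step 7. The phenyl ring arrives with 1.

Key step: step 3

Remark: every sp3 stereocentre made on the way (in 3, 8–11, 12–15) is destroyed by step 7. These compounds are racemic and, where relevant, diastereomer or keto–enol mixtures; they are drawn as keto forms without configuration, except 14 and 15, where the expected relative configuration is shown. Only the E styryl double bond, which comes from 1, has to survive.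

**Step 1**
Reactants: 1 (E)-cinnamaldehyde; 2 6-methylhept-5-en-2-one
Product: 4 (1E,3E)-9-methyl-1-phenyldeca-1,3,8-trien-5-one, via aldol 3 (not isolated)
Conditions: 2 (3 equiv), 10% aq. NaOH, EtOH, 0 °C to rt
Reagents that add atoms: none
Why: Claisen–Schmidt (crossed aldol) condensation; cinnamaldehyde cannot enolize, and under hydroxide only the aldol on the methyl side of the ketone dehydrates quickly (E1cB), so the linear dienone with a thermodynamically E new double bond should result and no stereocentre remains.

**Step 2**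
Reactants: 5 diethyl malonate; 6 prenyl bromide
Product: 7 diethyl 2-(3-methylbut-2-enyl)malonate
Conditions: NaOEt (1.0 equiv), 5 (1.5 equiv), EtOH, 0 °C to reflux
Reagents that add atoms: none
Why: Malonic ester alkylation; the sodium enolate of the malonate, kept in excess to suppress dialkylation, displaces bromide at the primary allylic carbon by SN2.

**Step 3**
Reactants: 4 (1E,3E)-9-methyl-1-phenyldeca-1,3,8-trien-5-one; 7 diethyl 2-(3-methylbut-2-enyl)malonate
Product: 9 ethyl 1,3-bis(3-methylbut-2-enyl)-2,4-dioxo-6-[(E)-2-phenylethenyl]cyclohexane-1-carboxylate (racemic diastereomer and enol mixture), via Michael adduct 8 (not isolated)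
Conditions: NaOEt (1.2 equiv), EtOH, reflux; cold 1 M HCl work-up
Reagents that add atoms: none
Why: Michael–Claisen (Michael–Dieckmann) annulation, the classical way from enones and malonic esters to cyclohexane-1,3-diones: the sodium enolate of 7 adds reversibly to the β-carbon of 4 (ring bond C1–C2) to give 8, proton exchange moves the ketone enolate to the CH2 on the far side of the carbonyl, and that enolate acylates one malonate ester (ring bond C3–C4) with loss of ethoxide. The ring closes in a geometrically favoured 6-(enolendo)-exo-trig Claisen condensation, and the product leaves all equilibria as the sodium enolate of the 1,3-dione, which is what should pull the hindered, reversible Michael step forward. Three sp3 centres arise (ring C1 with the styryl group, the quaternary C2, the enolizable C4); none is controlled and none needs to be, since all become aromatic carbons in step 7. The step needs 1,4- and not 1,6-addition, and closure from the enolate on the prenyl side. The 1,6-adduct could only close an eight-membered ring and the enolate at the inner α-carbon only a four-membered one, so reversible addition should funnel the material through the single six-membered closure. The E styryl double bond is left alone because after 1,4-addition it is no longer conjugated to the carbonyl group.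

**Step 4**
Reactants: 9 ethyl 1,3-bis(3-methylbut-2-enyl)-2,4-dioxo-6-[(E)-2-phenylethenyl]cyclohexane-1-carboxylate
Product: 11 2,4-bis(3-methylbut-2-enyl)-5-[(E)-2-phenylethenyl]cyclohexane-1,3-dione (racemic diastereomer and enol mixture), via keto acid 10 (not isolated)
Conditions: 2 M aq. NaOH, EtOH, reflux; then 1 M HCl to pH 3, 50 °C
Reagents that add atoms: none
Why: Saponification of the β-keto ester and decarboxylation of β-keto acid 10 through the usual cyclic transition state; under base the ring carbonyls are tied up as the dione enolate and are not attacked, and the acid stage is kept dilute and mild so that the prenyl groups do not cyclize onto the enol oxygen.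

**Step 5**
Reactants: 11 2,4-bis(3-methylbut-2-enyl)-5-[(E)-2-phenylethenyl]cyclohexane-1,3-dione
Product: 12 2,6-bis(3-methylbut-2-enyl)-5-[(E)-2-phenylethenyl]-3-(prop-2-enyloxy)cyclohex-2-en-1-one (racemic diastereomer mixture)
Conditions: allyl alcohol, PPh3, DIAD, THF, 0 °C to rt
Reagents that add atoms: allyl alcohol, C=CCO
Why: Mitsunobu O-alkylation of the acidic 1,3-dione; the enolate oxygen attacks the allyloxyphosphonium ion by SN2, oxygen alkylation is favoured because the central carbon is already substituted, and the oxygen at C5 (next to the ring CH2) should react ahead of the oxygen at C3 (next to the prenyl-bearing CH), all under neutral conditions that spare the prenyl groups.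

**Step 6**
Reactants: 12 2,6-bis(3-methylbut-2-enyl)-5-[(E)-2-phenylethenyl]-3-(prop-2-enyloxy)cyclohex-2-en-1-one
Product: 14 2,6-bis(3-methylbut-2-enyl)-5-[(E)-2-phenylethenyl]-6-(phenylselanyl)-3-(prop-2-enyloxy)cyclohex-2-en-1-one (racemic, PhSe trans to styryl), via lithium dienolate 13 (not isolated)
Conditions: LiN(iPr)2 (1.1 equiv), THF, −78 °C; PhSeCl (1.05 equiv), −78 °C; aq. NH4Cl
Reagents that add atoms: benzeneselenenyl chloride, Cl[Se]c1ccccc1
Why: Kinetic α'-deprotonation of a 3-alkoxycyclohex-2-enone gives the cross-conjugated dienolate 13, which is selenenylated at carbon much faster than PhSeCl adds to the prenyl double bonds; attack anti to the neighbouring styryl group should place selenium cis to the ring hydrogen at C1, as the syn-elimination of step 7 requires.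

**Step 7**
Reactants: 14 2,6-bis(3-methylbut-2-enyl)-5-[(E)-2-phenylethenyl]-6-(phenylselanyl)-3-(prop-2-enyloxy)cyclohex-2-en-1-one
Product: 17 2,6-bis(3-methylbut-2-enyl)-3-[(E)-2-phenylethenyl]-5-(prop-2-enyloxy)phenol, via selenoxide 15 (not isolated), via cyclohexadienone 16 (not isolated)
Conditions: mCPBA (1.0 equiv), CH2Cl2, −78 °C; then iPr2NH (3 equiv), −78 °C to rt
Reagents that add atoms: none
Why: Selenide oxidation and selenoxide syn-elimination; 15 should lose PhSeOH through the cis ring hydrogen at C1 (allylic to the styryl group) below room temperature, and the resulting cyclohexa-2,5-dienone 16 with a ring CH2 para to the carbonyl is the keto tautomer of a phenol and should aromatize at once, while mCPBA at −78 °C oxidizes selenium far faster than the alkenes and the amine traps PhSeOH.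

**Step 8**
Reactants: 17 2,6-bis(3-methylbut-2-enyl)-3-[(E)-2-phenylethenyl]-5-(prop-2-enyloxy)phenol
Product: 18 2-methoxy-1,3-bis(3-methylbut-2-enyl)-4-[(E)-2-phenylethenyl]-6-(prop-2-enyloxy)benzene
Conditions: MeI, K2CO3, DMF, rt to 40 °C
Reagents that add atoms: iodomethane, CI
Why: Williamson ether synthesis; the only free hydroxyl, although flanked by two prenyl groups, is methylated as its potassium phenoxide by the small electrophile MeI in a polar aprotic solvent.

**Step 9**
Reactants: 18 2-methoxy-1,3-bis(3-methylbut-2-enyl)-4-[(E)-2-phenylethenyl]-6-(prop-2-enyloxy)benzene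
Product: 19 chiricanine C, 3-methoxy-2,4-bis(3-methylbut-2-enyl)-5-[(E)-2-phenylethenyl]phenol
Conditions: Pd(PPh3)4 (5 mol %), morpholine, THF, rt
Reagents that add atoms: none
Why: Tsuji–Trost type deallylation; zerovalent palladium ionizes the aryl allyl ether to a π-allyl complex and the phenoxide, morpholine takes up the allyl group, the prenyl groups (no leaving group) and the stilbene are inert, and the absence of acid keeps the ortho-prenyl phenol from closing to a chroman.

**Compound list**

1 | (E)-cinnamaldehyde | O=C/C=C/c1ccccc1 | starting material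
2 | 6-methylhept-5-en-2-one | CC(=O)CCC=C(C)C | starting material
3 | (1E)-3-hydroxy-9-methyl-1-phenyldeca-1,8-dien-5-one (racemic aldol) | CC(C)=CCCC(=O)CC(O)/C=C/c1ccccc1 | intermediate
4 | (1E,3E)-9-methyl-1-phenyldeca-1,3,8-trien-5-one | CC(C)=CCCC(=O)/C=C/C=C/c1ccccc1 | intermediate
5 | diethyl malonate | CCOC(=O)CC(=O)OCC | starting material
6 | prenyl bromide (1-bromo-3-methylbut-2-ene) | CC(C)=CCBr | starting material
7 | diethyl 2-(3-methylbut-2-enyl)malonate | CCOC(=O)C(CC=C(C)C)C(=O)OCC | intermediate
8 | diethyl 2-(3-methylbut-2-enyl)-2-[(1E)-9-methyl-5-oxo-1-phenyldeca-1,8-dien-3-yl]propanedioate (racemic Michael adduct) | CCOC(=O)C(CC=C(C)C)(C(=O)OCC)C(/C=C/c1ccccc1)CC(=O)CCC=C(C)C | intermediate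
9 | ethyl 1,3-bis(3-methylbut-2-enyl)-2,4-dioxo-6-[(E)-2-phenylethenyl]cyclohexane-1-carboxylate (diastereomer and enol mixture) | CCOC(=O)C1(CC=C(C)C)C(=O)C(CC=C(C)C)C(=O)CC1/C=C/c1ccccc1 | intermediate
10 | 1,3-bis(3-methylbut-2-enyl)-2,4-dioxo-6-[(E)-2-phenylethenyl]cyclohexane-1-carboxylic acid | OC(=O)C1(CC=C(C)C)C(=O)C(CC=C(C)C)C(=O)CC1/C=C/c1ccccc1 | intermediate
11 | 2,4-bis(3-methylbut-2-enyl)-5-[(E)-2-phenylethenyl]cyclohexane-1,3-dione (diastereomer and enol mixture) | O=C1CC(/C=C/c2ccccc2)C(CC=C(C)C)C(=O)C1CC=C(C)C | intermediate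
12 | 2,6-bis(3-methylbut-2-enyl)-5-[(E)-2-phenylethenyl]-3-(prop-2-enyloxy)cyclohex-2-en-1-one (diastereomer mixture) | C=CCOC1=C(CC=C(C)C)C(=O)C(CC=C(C)C)C(/C=C/c2ccccc2)C1 | intermediate
13 | lithium 2,6-bis(3-methylbut-2-enyl)-3-[(E)-2-phenylethenyl]-5-(prop-2-enyloxy)cyclohexa-1,5-dien-1-olate | [Li+].[O-]C1=C(CC=C(C)C)C(/C=C/c2ccccc2)CC(OCC=C)=C1CC=C(C)C | intermediate
14 | 2,6-bis(3-methylbut-2-enyl)-5-[(E)-2-phenylethenyl]-6-(phenylselanyl)-3-(prop-2-enyloxy)cyclohex-2-en-1-one (racemic, PhSe trans to styryl; relative configuration shown) | C=CCOC1=C(CC=C(C)C)C(=O)[C@@](CC=C(C)C)([Se]c2ccccc2)[C@H](/C=C/c2ccccc2)C1 | intermediate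
15 | selenoxide of 14 (racemic, mixture at selenium) | C=CCOC1=C(CC=C(C)C)C(=O)[C@@](CC=C(C)C)([Se](=O)c2ccccc2)[C@H](/C=C/c2ccccc2)C1 | intermediate
16 | 2,6-bis(3-methylbut-2-enyl)-3-[(E)-2-phenylethenyl]-5-(prop-2-enyloxy)cyclohexa-2,5-dien-1-one | C=CCOC1=C(CC=C(C)C)C(=O)C(CC=C(C)C)=C(/C=C/c2ccccc2)C1 | intermediate
17 | 2,6-bis(3-methylbut-2-enyl)-3-[(E)-2-phenylethenyl]-5-(prop-2-enyloxy)phenol | C=CCOc1cc(/C=C/c2ccccc2)c(CC=C(C)C)c(O)c1CC=C(C)C | intermediate
18 | 2-methoxy-1,3-bis(3-methylbut-2-enyl)-4-[(E)-2-phenylethenyl]-6-(prop-2-enyloxy)benzene | C=CCOc1cc(/C=C/c2ccccc2)c(CC=C(C)C)c(OC)c1CC=C(C)C | intermediate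
19 | chiricanine C, 3-methoxy-2,4-bis(3-methylbut-2-enyl)-5-[(E)-2-phenylethenyl]phenol | COc1c(CC=C(C)C)c(O)cc(/C=C/c2ccccc2)c1CC=C(C)C | target

**Step count**

Total: 9 steps. Longest linear sequence: 8 steps (steps 1, 3, 4, 5, 6, 7, 8, 9); step 2 is a one-step side branch.

**Steps most likely to fail**

1. Step 3. The tertiary carbanion of 7 must add to a β-substituted dienone and build a quaternary carbon next to a tertiary one. The Michael equilibrium may lie on the side of the components, which leaves time for self-condensation of 4, for unproductive 1,6-addition and for ethoxide cleavage of the non-enolizable β-keto ester once it has formed. A shift of the ester group from C2 to C6 in the open-chain adduct (the abnormal Michael pathway) would be harmless, since the shifted isomer can close in the same way and should give the same dione 11 after step 4. Fallback: the annulation is run from 4 with unsubstituted diethyl malonate 5 (NaOEt, EtOH, reflux), where the Michael step is unhindered, to give ethyl 3-(3-methylbut-2-enyl)-2,4-dioxo-6-[(E)-2-phenylethenyl]cyclohexane-1-carboxylate F1. Its dianion (LiN(iPr)2, 2.2 equiv, THF, −78 to 0 °C) should be alkylated by prenyl bromide 6 at the more basic, ester-bearing carbon, which returns to the route at 9.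

2. Step 7. The selenoxide can also eliminate toward the allylic CH2 of the C2 prenyl group. That gives an exocyclic diene which does not aromatize by itself, and it becomes the only path if selenium was delivered cis to the styryl group in step 6. Selenium electrophiles may in addition attack the prenyl double bonds. Fallback: setting out from 12, the dienolate 13 is trapped with Me3SiCl to give the silyl dienol ether trimethyl{[2,6-bis(3-methylbut-2-enyl)-3-[(E)-2-phenylethenyl]-5-(prop-2-enyloxy)cyclohexa-1,5-dien-1-yl]oxy}silane F2, a doubly oxygenated cyclohexa-1,3-diene. DDQ (1.0 equiv, 2,6-lutidine, CH2Cl2, 0 °C) should abstract hydride from either ring sp3 carbon and, after proton loss, give the aryl silyl ether trimethyl{2,6-bis(3-methylbut-2-enyl)-3-[(E)-2-phenylethenyl]-5-(prop-2-enyloxy)phenoxy}silane F3, with no regiochemical choice to be made. K2CO3 in MeOH removes the silyl group and the route is rejoined at 17.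

3. Step 5. The two dione oxygens differ only by CH2 against CH(prenyl) as neighbour, so discrimination may be poor, and some C-allylation at the central carbon may occur. Fallback: the oxygens are told apart after aromatization instead. Setting out from 11, Me3SiCl/Et3N and then LiN(iPr)2/Me3SiCl at −78 °C give the bis(silyl) dienol ether 1,3-bis(trimethylsilyloxy)-2,4-bis(3-methylbut-2-enyl)-5-[(E)-2-phenylethenyl]cyclohexa-1,3-diene F4 (either diene regioisomer serves). DDQ (1.0 equiv, CH2Cl2, 0 °C) dehydrogenates it to the bis(silyl) resorcinol ether 1,3-bis(trimethylsilyloxy)-2,4-bis(3-methylbut-2-enyl)-5-[(E)-2-phenylethenyl]benzene F5, and K2CO3/MeOH frees the resorcinol 2,4-bis(3-methylbut-2-enyl)-5-[(E)-2-phenylethenyl]benzene-1,3-diol F6. iPr3SiCl/imidazole in DMF should silylate only the hydroxyl that has one ortho hydrogen, to give the mono-silyl ether 2,6-bis(3-methylbut-2-enyl)-3-[(E)-2-phenylethenyl]-5-[tri(propan-2-yl)silyloxy]phenol F7. MeI/K2CO3 in DMF then methylates the remaining hindered hydroxyl to the methyl ether [3-methoxy-2,4-bis(3-methylbut-2-enyl)-5-[(E)-2-phenylethenyl]phenoxy]tri(propan-2-yl)silane F8, and Bu4NF in THF at 0 °C comes back to the route at 19.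

**Further compounds**

F1 | step 3 | ethyl 3-(3-methylbut-2-enyl)-2,4-dioxo-6-[(E)-2-phenylethenyl]cyclohexane-1-carboxylate | CCOC(=O)C1C(=O)C(CC=C(C)C)C(=O)CC1/C=C/c1ccccc1
F2 | step 7 | trimethyl{[2,6-bis(3-methylbut-2-enyl)-3-[(E)-2-phenylethenyl]-5-(prop-2-enyloxy)cyclohexa-1,5-dien-1-yl]oxy}silane | C[Si](C)(C)OC1=C(CC=C(C)C)C(/C=C/c2ccccc2)CC(OCC=C)=C1CC=C(C)C
F3 | step 7 | trimethyl{2,6-bis(3-methylbut-2-enyl)-3-[(E)-2-phenylethenyl]-5-(prop-2-enyloxy)phenoxy}silane | C[Si](C)(C)Oc1c(CC=C(C)C)c(/C=C/c2ccccc2)cc(OCC=C)c1CC=C(C)C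
F4 | step 5 | 1,3-bis(trimethylsilyloxy)-2,4-bis(3-methylbut-2-enyl)-5-[(E)-2-phenylethenyl]cyclohexa-1,3-diene | C[Si](C)(C)OC1=C(CC=C(C)C)C(O[Si](C)(C)C)=C(CC=C(C)C)C(/C=C/c2ccccc2)C1
F5 | step 5 | 1,3-bis(trimethylsilyloxy)-2,4-bis(3-methylbut-2-enyl)-5-[(E)-2-phenylethenyl]benzene | C[Si](C)(C)Oc1cc(/C=C/c2ccccc2)c(CC=C(C)C)c(O[Si](C)(C)C)c1CC=C(C)C
F6 | step 5 | 2,4-bis(3-methylbut-2-enyl)-5-[(E)-2-phenylethenyl]benzene-1,3-diol | Oc1cc(/C=C/c2ccccc2)c(CC=C(C)C)c(O)c1CC=C(C)C
F7 | step 5 | 2,6-bis(3-methylbut-2-enyl)-3-[(E)-2-phenylethenyl]-5-[tri(propan-2-yl)silyloxy]phenol | CC(C)[Si](Oc1cc(/C=C/c2ccccc2)c(CC=C(C)C)c(O)c1CC=C(C)C)(C(C)C)C(C)C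
F8 | step 5 | [3-methoxy-2,4-bis(3-methylbut-2-enyl)-5-[(E)-2-phenylethenyl]phenoxy]tri(propan-2-yl)silane | CC(C)[Si](Oc1cc(/C=C/c2ccccc2)c(CC=C(C)C)c(OC)c1CC=C(C)C)(C(C)C)C(C)C
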